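**Plan**
- Cuts: the O1–C2 bond of ring C goes first, taking the flavone back to an o-hydroxyaryl ynone masked as its methoxymethyl (MOM) ether. C4a–C4 and C4–C3 are then cut together. The iodide and the alkyne go back to plain arene C–H bonds.
- Feature: C4 is a single carbonyl carbon between C4a of ring A (its neighbours C5 and C8a both carry oxygen) and the C3–C2 pair that bears ring B. C4=O can therefore enter as carbon monoxide between an aryl iodide and a terminal alkyne.
- Forward: rings A and B are purchased arenes, each functionalised by lithiation between two 1,3-related oxygens. The chain C4a–C4–C3–C2–C1' is joined in one three-component coupling, and ring C closes last through O1–C2.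
- The oxygen destined to be O1 is the only one carried as an acid-labile acetal. All the others are methyl ethers.
- Stereochemistry: the target has no stereocentre and no configured double bond. Only regiochemistry needs control (the lithiation sites, and six- against five-membered closure).

Key step: step 5

Remark: flavone numbering (O1, C2, C3, C4, C4a, C5 to C8, C8a, primed locants for ring B) is used for all intermediates. The two enaminone intermediates of the last step are drawn as the E isomers expected for a secondary-amine adduct, and this geometry disappears on ring closure.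

**Step 1**
Reactants: 1 3,4-dimethoxyphenol; 2 chloromethyl methyl ether
Product: 3 1,2-dimethoxy-4-(methoxymethoxy)benzene
Conditions: MOMCl, K2CO3, acetone, 0 °C to rt
Reagents that add atoms: chloromethyl methyl ether (compound 2), COCCl
Why: Williamson-type O-alkylation (MOM protection) of the phenoxide by the very electrophilic α-chloro ether is fast under mild carbonate base, and it gives the future O1 an acid-labile mask while installing a strong directing group for the next step.

**Step 2**
Reactants: 3 1,2-dimethoxy-4-(methoxymethoxy)benzene
Product: 5 2-iodo-3,4-dimethoxy-1-(methoxymethoxy)benzene, via ring A aryllithium 4 (not isolated)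
Conditions: n-BuLi, THF, 0 °C; then I2, THF, −78 °C to rt
Reagents that add atoms: iodine, II
Why: Directed ortho-metalation removes the hydrogen at the future C4a, which is acidified and coordinated by both the OMOM group (future C8a) and the adjacent OMe group (future C5) in a cooperative 1,3-effect, and the aryllithium is trapped by I2 without harm to the acetal or the ethers.

**Step 3**
Reactants: 6 1,2,4-trimethoxybenzene
Product: 9 2,3,6-trimethoxybenzaldehyde, via ring B aryllithium 7 (not isolated), via lithium hemiaminolate 8 (not isolated)
Conditions: n-BuLi, THF, 0 °C to rt; then DMF, 0 °C; then H2O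
Reagents that add atoms: N,N-dimethylformamide, CN(C)C=O
Why: Directed ortho-metalation followed by DMF formylation works because the hydrogen flanked by the 2- and 4-methoxy groups of 6 (future C1') is the most acidic and doubly coordinated site, and the tetrahedral lithium hemiaminolate resists further addition until water releases the aldehyde.

**Step 4**
Reactants: 9 2,3,6-trimethoxybenzaldehyde
Product: 10 2-ethynyl-1,3,4-trimethoxybenzene
Conditions: dimethyl (1-diazo-2-oxopropyl)phosphonate, K2CO3, MeOH, rt
Reagents that add atoms: dimethyl (1-diazo-2-oxopropyl)phosphonate (Ohira–Bestmann reagent), COP(=O)(OC)C(=[N+]=[N-])C(C)=O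
Why: In the Ohira–Bestmann variant of the Seyferth–Gilbert homologation, methanolysis of the reagent gives the diazomethylphosphonate anion, which olefinates the non-enolisable aldehyde in Horner–Wadsworth–Emmons fashion, and loss of N2 with a 1,2-hydride shift gives the terminal alkyne under conditions that leave the methyl ethers alone.

**Step 5**
Reactants: 5 2-iodo-3,4-dimethoxy-1-(methoxymethoxy)benzene; 10 2-ethynyl-1,3,4-trimethoxybenzene; 11 carbon monoxide
Product: 12 1-[2,3-dimethoxy-6-(methoxymethoxy)phenyl]-3-(2,3,6-trimethoxyphenyl)prop-2-yn-1-one
Conditions: PdCl2(PPh3)2 (5 mol %), CuI (2 mol %), Et3N, degassed THF, CO (3 bar), 50 °C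
Reagents that add atoms: carbon monoxide (compound 11), [C-]#[O+]
Why: PdCl2(PPh3)2, a divalent palladium precatalyst, is reduced in the flask to zerovalent Pd(PPh3)2, which inserts into the C4a–I bond of 5 to give ArPdI(PPh3)2; CO binds and the aryl group migrates onto it to give the acyl complex ArC(O)PdI(PPh3)2, the alkynylcopper Ar'C≡CCu formed from 10, CuI and Et3N transfers its alkynyl group to palladium, and reductive elimination makes C4–C3 and regenerates the zerovalent catalyst. The closest known reaction type is the carbonylative Sonogashira coupling of aryl iodides with terminal arylalkynes, a standard entry to the diaryl ynones used for flavones. Two skeletal bonds (C4a–C4 and C4–C3) are formed, no ring is closed and no stereocentre is created, so there is no mode of closure or facial control to consider. The selectivity required is chemoselectivity for CO insertion over direct aryl–alkynyl coupling, and the substrate secures it: the C5 methoxy and C8a OMOM groups screen the aryl–palladium carbon against transmetalation, while relief of that crowding and the electron-rich nature of the migrating aryl group accelerate migration to CO, which 3 bar of gas keeps available. Once CO has been inserted the metal is one atom removed from the di-ortho-substituted carbon, so the alkynyl transfer and the reductive elimination occur at an uncongested acyl centre. Et3N is tertiary and cannot add to the ynone, the MOM acetal and the methyl ethers are inert to the mildly basic medium, and rigorous exclusion of oxygen together with a low CuI loading suppresses Glaser-type dimerisation of 10.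

**Step 6**
Reactants: 12 1-[2,3-dimethoxy-6-(methoxymethoxy)phenyl]-3-(2,3,6-trimethoxyphenyl)prop-2-yn-1-one
Product: 15 5,6,2',3',6'-pentamethoxyflavone, via MOM-protected enaminone 13 (not isolated), via phenolic enaminone 14 (not isolated)
Conditions: pyrrolidine, MeOH, 50 °C; evaporate; then 3 M aq HCl, THF, 60 °C
Reagents that add atoms: none
Why: Aza-Michael addition of the small, strongly nucleophilic secondary amine turns the ynone into a β-amino enone, so that once aqueous acid has hydrolysed the MOM acetal the C8a phenol can only attack C2 in a 6-endo addition–elimination (the classical o-hydroxyaryl enaminone to chromone closure) that expels pyrrolidine, which excludes 5-exo closure, while dilute HCl leaves the five aryl methyl ethers intact.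

**Compound list**
1 | 3,4-dimethoxyphenol | COc1ccc(O)cc1OC | starting material
2 | chloromethyl methyl ether | COCCl | starting material
3 | 1,2-dimethoxy-4-(methoxymethoxy)benzene | COCOc1ccc(OC)c(OC)c1 | intermediate
4 | [2,3-dimethoxy-6-(methoxymethoxy)phenyl]lithium | [Li]c1c(OCOC)ccc(OC)c1OC | intermediate
5 | 2-iodo-3,4-dimethoxy-1-(methoxymethoxy)benzene | COCOc1ccc(OC)c(OC)c1I | intermediate
6 | 1,2,4-trimethoxybenzene | COc1ccc(OC)c(OC)c1 | starting material
7 | (2,3,6-trimethoxyphenyl)lithium | [Li]c1c(OC)ccc(OC)c1OC | intermediate
8 | lithium (dimethylamino)(2,3,6-trimethoxyphenyl)methanolate, racemic | [Li]OC(N(C)C)c1c(OC)ccc(OC)c1OC | intermediate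
9 | 2,3,6-trimethoxybenzaldehyde | O=Cc1c(OC)ccc(OC)c1OC | intermediate
10 | 2-ethynyl-1,3,4-trimethoxybenzene | C#Cc1c(OC)ccc(OC)c1OC | intermediate
11 | carbon monoxide | [C-]#[O+] | starting material
12 | 1-[2,3-dimethoxy-6-(methoxymethoxy)phenyl]-3-(2,3,6-trimethoxyphenyl)prop-2-yn-1-one | COCOc1ccc(OC)c(OC)c1C(=O)C#Cc2c(OC)ccc(OC)c2OC | intermediate
13 | (E)-1-[2,3-dimethoxy-6-(methoxymethoxy)phenyl]-3-(pyrrolidin-1-yl)-3-(2,3,6-trimethoxyphenyl)prop-2-en-1-one | COCOc1ccc(OC)c(OC)c1C(=O)/C=C(/N2CCCC2)c3c(OC)ccc(OC)c3OC | intermediate
14 | (E)-1-(6-hydroxy-2,3-dimethoxyphenyl)-3-(pyrrolidin-1-yl)-3-(2,3,6-trimethoxyphenyl)prop-2-en-1-one | Oc1ccc(OC)c(OC)c1C(=O)/C=C(/N2CCCC2)c3c(OC)ccc(OC)c3OC | intermediate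
15 | 5,6,2',3',6'-pentamethoxyflavone | COc1ccc(OC)c(-c2cc(=O)c3c(OC)c(OC)ccc3o2)c1OC | target

Total step count: 6
Longest linear sequence: 4 steps (steps 1, 2, 5, 6 or steps 3, 4, 5, 6)

**Steps most likely to fail**

**Step 5.** Oxidative addition into the crowded, electron-rich C4a–I bond may be slowed further by CO binding to zerovalent palladium. Oxidative dimerisation of the alkyne or non-carbonylative coupling could then take over.

The fallback sets out from 3 and 10 and returns at 12. It forms the same two bonds one after the other by polar chemistry.
- Compound 3 is lithiated to 4 as in step 2 and quenched with DMF to give 2,3-dimethoxy-6-(methoxymethoxy)benzaldehyde F1.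
- Compound 10 is deprotonated with n-BuLi in THF at −78 °C to [(2,3,6-trimethoxyphenyl)ethynyl]lithium F2.
- The slim acetylide adds to the hindered formyl group to give rac-1-[2,3-dimethoxy-6-(methoxymethoxy)phenyl]-3-(2,3,6-trimethoxyphenyl)prop-2-yn-1-ol F3.
- MnO2 in CH2Cl2 oxidises this doubly activated alcohol to 12.

**Step 6.** Amine addition at C2 may be slow, because ring B places two ortho methoxy groups beside the triple bond and donates electron density into it. Unreacted ynone would then meet the liberated phenol in the acid stage without regiochemical guidance.

The fallback sets out from 12 and returns at 15. It closes the ring directly on the triple bond.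
- The acetal is cleaved first with dilute HCl in aqueous THF at rt to give 1-(6-hydroxy-2,3-dimethoxyphenyl)-3-(2,3,6-trimethoxyphenyl)prop-2-yn-1-one F4.
- TfOH in CH2Cl2 then promotes the known Brønsted-acid 6-endo-dig cyclisation of o-alkynoylphenols.
- Protonation of the C4 carbonyl polarises the alkyne towards C2, where the 2'- and 6'-methoxy groups stabilise the developing positive charge, so the phenol attacks C2.

**Step 4.** Attack of the diazophosphonate anion on the doubly ortho-substituted, electron-rich formyl group may be slower than base-induced decay of the reagent, leaving conversion incomplete.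

The fallback sets out from 6 and returns at 10. It builds the C1'–alkyne bond by cross-coupling and does not use the aldehyde.
- Compound 6 is lithiated to 7 as in step 3 and quenched with I2 to give 2-iodo-1,3,4-trimethoxybenzene F5.
- Sonogashira coupling with ethynyltrimethylsilane (PdCl2(PPh3)2, CuI, Et3N, 60 °C) gives trimethyl[(2,3,6-trimethoxyphenyl)ethynyl]silane F6.
- K2CO3 in MeOH removes the silyl group to give 10.

**Further compounds**
F1 | step 5 | 2,3-dimethoxy-6-(methoxymethoxy)benzaldehyde | COCOc1ccc(OC)c(OC)c1C=O
F2 | step 5 | [(2,3,6-trimethoxyphenyl)ethynyl]lithium | [Li]C#Cc1c(OC)ccc(OC)c1OC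
F3 | step 5 | rac-1-[2,3-dimethoxy-6-(methoxymethoxy)phenyl]-3-(2,3,6-trimethoxyphenyl)prop-2-yn-1-ol | COCOc1ccc(OC)c(OC)c1C(O)C#Cc2c(OC)ccc(OC)c2OC
F4 | step 6 | 1-(6-hydroxy-2,3-dimethoxyphenyl)-3-(2,3,6-trimethoxyphenyl)prop-2-yn-1-one | COc1ccc(O)c(C(=O)C#Cc2c(OC)ccc(OC)c2OC)c1OC
F5 | step 4 | 2-iodo-1,3,4-trimethoxybenzene | COc1ccc(OC)c(OC)c1I
F6 | step 4 | trimethyl[(2,3,6-trimethoxyphenyl)ethynyl]silane | COc1ccc(OC)c(C#C[Si](C)(C)C)c1OC
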